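Start with the easy step: the ochre flask holds twice the precatalyst of teal at the same substrate, so compare the two flasks by [precatalyst] × time.

| setting | ochre | teal | flask |
|---|---|---|---|
| substrate | 1.5 M | 1.5 M | 1.5 M |
| precatalyst | 0.1 mol% | 0.05 mol% | 0.1 mol% |
| remark | the very flask that is asked about, followed so far | run made earlier |  |
| time |  |  | 6.0 h |

ochre run (percent of the substrate charged)

| time / min | substrate / % | target / % |
|---|---|---|
| 5.00 | 99.3 | 2.5 |
| 15.0 | 95.5 | 4.0 |
| 25.0 | 90.9 | 6.6 |
| 40.0 | 83.2 | 17.0 |
| 60.0 | 73.3 | 27.9 |
| 80.0 | 63.0 | 34.0 |

teal run (percent of the substrate charged)

| time / h | substrate / % | target / % |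
|---|---|---|
| 0.667 | 91.7 | 8.9 |
| 1.33 | 79.0 | 18.8 |
| 2.00 | 67.7 | 27.5 |
| 3.00 | 58.0 | 39.2 |
| 4.00 | 46.8 | 52.2 |

(standard deviation of a reading: 1 percentage point)

- which holds at 6.0 h: what has brought the reaction to rest, or that it has not come to rest (forward and back rates have come level / it is still moving / no working catalyst is left / all of the substrate has reacted)
- part of the substrate gone at 6.0 h
- the target standing at 6.0 h, as a percentage of the substrate charged

- the numbers in the tables scatter by 1 percentage point (one standard deviation)
- the reaction counts as stopped when no species that holds the substrate changes by six tenths of a point or more over the second half of the time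

Divide that product for the ochre flask at the asked time by teal's at its last reading. This gives 3.00, the dose ratio D: how many teal runs of catalyst-time the flask has had. If the loss is pseudo-first-order in substrate, the fraction left is teal's last fraction raised to the power D. My reckoning therefore leaves 10.3%, a conversion of 89.7%.

Is one number enough? Teal at 2.00 h should show 68.4% and reads 67.7%. Ochre at 80.0 min, with D of 0.667, should show 60.3% but reads 63.0%, more than the rule gives, so at this reading the rule runs slightly ahead of the ochre flask. For the ochre flask at 3.00 h the rule gives 32.0%, so by my reckoning substrate falls by 22 percentage points over the second half of the time and the flask is still moving. Target should follow conversion, since teal's substrate and target sum to 99.0%.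

The forecast says it is still moving, with conversion 90% (78% to 97%) and target 89% (75% to 96%), noting “No plateau appears up to 53% conversion”.

At the asked time the ochre flask gives this: it is still moving, with conversion 88.3% and target 85.5%, and 12% of the substrate left against the 10.3% from D.

    substrate + catalyst ⇌ target + catalyst, rate k1*[substrate]*[catalyst] forward; the back reaction follows from the equilibrium constant (K = 30.0, k = 0.106 M⁻¹ s⁻¹)
    substrate + catalyst ⇌ isomer of the product + catalyst, rate k2*[substrate]*[catalyst] forward; the back reaction follows from the equilibrium constant (K = 0.130, k = 0.00693 M⁻¹ s⁻¹)
    precatalyst ⇌ catalyst (K = 2.43, k = 7.51 × 10⁻⁴ s⁻¹)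

The rate carries [catalyst], which at the asked time stands at 70.8% of its own charge in the ochre flask and 70.8% of its own charge in the neighbour with 0.38 M substrate, same loading and time. There D is 0.760, so the rule leaves 56.2%. This change of substrate leaves the forecast's range: the neighbour's conversion of 45.9% lies below the low end of 78%. The neighbour holds 54.1% substrate, with target at 43.5%.

The earlier runs and the new flask are simulated with constants of no real substance.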